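**Retrosynthetic overview**
1. The dihydropyranone is formed last, by acid cyclodehydration of a δ-hydroxy-β-diketone that comes from hydration (Et2NH, then aqueous acid) of a hydroxy-ynone.
2. The ynone comes from C-acylation of dilithiated (S)-pent-4-yn-2-ol by a tricyclic aryl δ-lactone, which protects the phenol and activates the acyl group at once.
3. The lactone comes from the key reversed-polarity bond ArC6–CH2: Negishi coupling of unprotected 6-iodoeugenin with the zinc homoenolate of methyl (S)-3-bromo-2-methylpropanoate. The aryl iodide carbon and the ester β-carbon are both natural electrophiles, and the side-chain stereocentre is carried in from the chiral pool.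
4. 6-Iodoeugenin comes from eugenin, which comes from noreugenin.
5. Ring order: chromone (purchased intact), then a transient δ-lactone (closed in step 3, opened in step 4), then the dihydropyranone (step 5).

Assumption: noreugenin, methyl (S)-3-bromo-2-methylpropanoate and (S)-pent-4-yn-2-ol are taken as purchasable catalogue compounds.

Step 1
Reactants: 1 noreugenin (5,7-dihydroxy-2-methyl-4H-chromen-4-one)
Product: 2 eugenin (5-hydroxy-7-methoxy-2-methyl-4H-chromen-4-one)
Conditions: Me2SO4 (1.05 equiv), K2CO3 (1.1 equiv), acetone, reflux, 4 h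
Reagents that add atoms: dimethyl sulfate, COS(=O)(=O)OC
Why: Williamson O-methylation; the 7-OH is the acidic, free phenol, whereas the 5-OH is locked in a hydrogen bond to the C4 carbonyl, so one equivalent of Me2SO4 methylates O7 only.

Step 2
Reactants: 2 eugenin
Product: 3 6-iodoeugenin (5-hydroxy-6-iodo-7-methoxy-2-methyl-4H-chromen-4-one)
Conditions: BnMe3NICl2 (1.05 equiv), CaCO3 (1.5 equiv), CH2Cl2/MeOH 5:2, rt, 12 h
Reagents that add atoms: benzyltrimethylammonium dichloroiodate, C[N+](C)(C)Cc1ccccc1.Cl[I-]Cl
Why: Electrophilic aromatic iodination; with the 5-OH free, dichloroiodate attacks C6 (ortho to the chelated phenol, between the two oxygens) in preference to C8, and CaCO3 takes up the HCl.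

Step 3
Reactants: 3 6-iodoeugenin; 4 methyl (S)-3-bromo-2-methylpropanoate
Product: 7 (3R)-5-methoxy-3,8-dimethyl-3,4-dihydro-2H,10H-pyrano[2,3-f]chromene-2,10-dione (δ-lactone closed from O5 onto the side-chain carboxyl), via zinc homoenolate 5 (not isolated), via hydroxy ester 6 (not isolated)
Conditions: 4 (2.5 equiv), Zn dust (BrCH2CH2Br/TMSCl-activated), LiCl, THF, 50 °C; then 3, Pd(OAc)2 (5 mol%), SPhos (10 mol%), THF/DMA, slow addition, 25→50 °C; aq. NH4Cl wash; then TsOH·H2O (20 mol%), PhMe, 110 °C, MeOH distilled off
Reagents that add atoms: none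
Why: Negishi cross-coupling of a chelate-stabilised β-zincio ester (zinc homoenolate), which is only weakly basic toward the chelated phenol and transmetalates to the aryl–palladium iodide formed from 3 under SPhos ligation, so two natively electrophilic carbons (aryl iodide carbon, ester β-carbon) are joined; the stereocentre comes unchanged from 4 because it is not the metalated carbon, and acid-catalysed transesterification then closes the lactone.

Step 4
Reactants: 7 tricyclic lactone; 8 (S)-pent-4-yn-2-ol
Product: 10 5-hydroxy-6-[(2R,7S)-7-hydroxy-2-methyl-3-oxooct-4-yn-1-yl]-7-methoxy-2-methyl-4H-chromen-4-one, via dilithio alkynolate 9 (not isolated)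
Conditions: 8 (1.5 equiv), n-BuLi (3.0 equiv), THF, −78→−20 °C; then 7 added at −78 °C, 1 h; AcOH quench at −78 °C
Reagents that add atoms: none
Why: Nucleophilic acyl substitution (alkynylation of an aryl lactone); the acetylide carbon of the dianion is its most nucleophilic site and adds once to the activated aryl ester, the cyclic lactolate resisting a second addition at −78 °C, so the phenol is released as the ynone forms, and both stereocentres are carried through untouched with a cold quench limiting enolisation.

Step 5
Reactants: 10 hydroxy-ynone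
Product: 13 5-hydroxy-7-methoxy-2-methyl-6-{(2R)-2-[(2S)-2-methyl-4-oxo-3,4-dihydro-2H-pyran-6-yl]propyl}-4H-chromen-4-one (target), via enaminone 11 (not isolated), via hydroxy diketone 12 (not isolated)
Conditions: Et2NH (2 equiv), EtOH, 0 °C→rt, 1 h; evaporate; TsOH·H2O (1.5 equiv), THF/H2O 10:1, rt→40 °C
Reagents that add atoms: water, O
Why: Aza-Michael addition of Et2NH to the ynone gives the β-enaminone, acid hydrolysis gives the δ-hydroxy-β-diketone, and acid-catalysed cyclodehydration (hemiketalisation by the secondary alcohol, loss of water) gives the vinylogous ester; the ring C–O stereocentre comes from 8 with its C–O bond intact, and the side-chain stereocentre is not touched.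

**Compound list**
1 | noreugenin (5,7-dihydroxy-2-methyl-4H-chromen-4-one) | Oc1cc2oc(C)cc(=O)c2c(O)c1 | starting material
2 | eugenin (5-hydroxy-7-methoxy-2-methyl-4H-chromen-4-one) | COc1cc2oc(C)cc(=O)c2c(O)c1 | intermediate
3 | 5-hydroxy-6-iodo-7-methoxy-2-methyl-4H-chromen-4-one | COc1cc2oc(C)cc(=O)c2c(O)c1I | intermediate
4 | methyl (S)-3-bromo-2-methylpropanoate | COC(=O)[C@H](C)CBr | starting material
5 | (S)-(3-methoxy-2-methyl-3-oxopropyl)zinc bromide | COC(=O)[C@H](C)C[Zn]Br | intermediate
6 | methyl (2R)-3-(5-hydroxy-7-methoxy-2-methyl-4-oxo-4H-chromen-6-yl)-2-methylpropanoate | COc1cc2oc(C)cc(=O)c2c(O)c1C[C@@H](C)C(=O)OC | intermediate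
7 | (3R)-5-methoxy-3,8-dimethyl-3,4-dihydro-2H,10H-pyrano[2,3-f]chromene-2,10-dione | COc1cc2oc(C)cc(=O)c2c2c1C[C@@H](C)C(=O)O2 | intermediate
8 | (S)-pent-4-yn-2-ol | C#CC[C@H](C)O | starting material
9 | lithium (S)-5-lithiopent-4-yn-2-olate | [Li]C#CC[C@H](C)O[Li] | intermediate
10 | 5-hydroxy-6-[(2R,7S)-7-hydroxy-2-methyl-3-oxooct-4-yn-1-yl]-7-methoxy-2-methyl-4H-chromen-4-one | COc1cc2oc(C)cc(=O)c2c(O)c1C[C@@H](C)C(=O)C#CC[C@H](C)O | intermediate
11 | 6-[(2R,4E,7S)-5-(diethylamino)-7-hydroxy-2-methyl-3-oxooct-4-en-1-yl]-5-hydroxy-7-methoxy-2-methyl-4H-chromen-4-one | COc1cc2oc(C)cc(=O)c2c(O)c1C[C@@H](C)C(=O)/C=C(/N(CC)CC)C[C@H](C)O | intermediate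
12 | 5-hydroxy-6-[(2R,7S)-7-hydroxy-2-methyl-3,5-dioxooctyl]-7-methoxy-2-methyl-4H-chromen-4-one | COc1cc2oc(C)cc(=O)c2c(O)c1C[C@@H](C)C(=O)CC(=O)C[C@H](C)O | intermediate
13 | 5-hydroxy-7-methoxy-2-methyl-6-{(2R)-2-[(2S)-2-methyl-4-oxo-3,4-dihydro-2H-pyran-6-yl]propyl}-4H-chromen-4-one | COc1cc2oc(C)cc(=O)c2c(O)c1C[C@@H](C)C1=CC(=O)C[C@H](C)O1 | target

**Totals**
Total step count: 5. Longest linear sequence: 5 steps (1 → 2 → 3 → 7 → 10 → 13).

**Three steps most likely to fail**

Step 3 (the key coupling). The iodide carries two ortho substituents and a free phenol, so protonolysis of the zinc reagent, slow transmetalation or β-hydride loss may win. The fallback sets out from 3 and comes back at 7. Acetylate 3 (Ac2O, pyridine, DMAP cat., 50 °C) to 5-acetoxy-6-iodo-7-methoxy-2-methyl-4H-chromen-4-one F1, so that palladium sees no acidic proton. Couple F1 with zinc reagent 5 under the same Pd(OAc)2/SPhos system to give methyl (2R)-3-(5-acetoxy-7-methoxy-2-methyl-4-oxo-4H-chromen-6-yl)-2-methylpropanoate F2. Heat F2 with TsOH·H2O and a trace of MeOH in PhMe at 110 °C; the acetyl group leaves as methyl acetate and the freed phenol closes onto the ester to give 7.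

Step 4. The acetylide may deprotonate the chromone 2-methyl group, the alkoxide end may O-acylate, a second acetylide may add, or the α-stereocentre may epimerise. The fallback sets out from 7 and comes back at 10. Open 7 with MeNHOMe·HCl/Me3Al (CH2Cl2, 0 °C→rt) to (2R)-3-(5-hydroxy-7-methoxy-2-methyl-4-oxo-4H-chromen-6-yl)-N-methoxy-N,2-dimethylpropanamide F3. Treat F3 with 9 (3.5 equiv, THF, −78→−20 °C). The chromone is then a deactivated phenoxide and the chelated tetrahedral intermediate stops cleanly at the ketone stage, giving 10 on quench.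

Step 5. The amine could attack the chromone, the δ-hydroxyl could eliminate, the centre next to the diketone could epimerise, or the 5-OH could compete for the ketone (chromene or spiroketal isomers; these should revert to 13 by reversible oxa-Michael steps, since 13 keeps the vinylogous ester and the chelated phenol). The fallback sets out from 8 and 7 and comes back at 12. Hydrate the small fragment first: 8 with Hg(OTf)2 (2 mol%), H2O, MeCN, rt (Markovnikov) gives (S)-4-hydroxypentan-2-one F4. LiN(i-Pr)2 (2.1 equiv, THF, −78 °C) converts F4 into dilithium (S)-4-oxidopent-1-en-2-olate F5, the kinetic terminal enolate. Acylate F5 (2.2 equiv) with 7 at −78 °C (Claisen-type C-acylation, phenoxide as leaving group) and quench with AcOH to give 12 directly, which is cyclodehydrated as in the second half of step 5 (TsOH·H2O, CH2Cl2, rt) to 13. This removes the amine and the aqueous hydration from the advanced intermediate.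

Further compounds
F1 | step 3 | 5-acetoxy-6-iodo-7-methoxy-2-methyl-4H-chromen-4-one | COc1cc2oc(C)cc(=O)c2c(OC(C)=O)c1I
F2 | step 3 | methyl (2R)-3-(5-acetoxy-7-methoxy-2-methyl-4-oxo-4H-chromen-6-yl)-2-methylpropanoate | COc1cc2oc(C)cc(=O)c2c(OC(C)=O)c1C[C@@H](C)C(=O)OC
F3 | step 4 | (2R)-3-(5-hydroxy-7-methoxy-2-methyl-4-oxo-4H-chromen-6-yl)-N-methoxy-N,2-dimethylpropanamide | COc1cc2oc(C)cc(=O)c2c(O)c1C[C@@H](C)C(=O)N(C)OC
F4 | step 5 | (S)-4-hydroxypentan-2-one | CC(=O)C[C@H](C)O
F5 | step 5 | dilithium (S)-4-oxidopent-1-en-2-olate | C=C(O[Li])C[C@H](C)O[Li]
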